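The route cuts the C3–C4 bond of the tetrahydrofuran ring. It exploits the pseudo-meso core (O1, C2-aryl, C3-Me, C4-Me, C5-aryl; 2,3-trans, 3,4-cis, 4,5-trans): opening C3–C4 and taking one hydrogen from each methyl reveals a (1R,1'S)-bis(1-arylallyl) ether whose two vinyl groups are interchangeable. One hydrogen-atom-transfer radical cyclisation adds H to either CH2 terminus, closes the ring 5-exo at C3–C4 and turns both vinyl ends into the two methyl groups, setting both methyl-bearing stereocentres. The precursor is assembled from three bought arenes by Suzuki coupling, asymmetric hydrogenation and iridium-catalysed allylic etherification.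

Key step: step 12

Assumption: the ligand enantiomers named in steps 5 and 11 are those expected from the accepted models for these ligand families to give the drawn configurations; the antipodal ligand is used if a pilot run shows the opposite sense.

Numbering used below: ring atoms are O1, C2 (bearing ring A, the trisubstituted arene), C3, C4 and C5 (bearing ring C, the 4-oxygenated phenyl); ring B is the arene of the side chain.

Step 1
Reactants: 1 1-(benzyloxy)-4-iodobenzene; 2 propyne
Product: 3 1-(benzyloxy)-4-(prop-1-yn-1-yl)benzene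
Conditions: Pd(PPh3)2Cl2 (2 mol%), CuI (4 mol%), Et3N, THF, propyne (THF solution, excess), rt, sealed vessel
Reagents that add atoms: none
Why: Sonogashira coupling of an aryl iodide with a small terminal alkyne runs at room temperature and leaves the benzyl ether alone.

Step 2
Reactants: 3 1-(benzyloxy)-4-(prop-1-yn-1-yl)benzene
Product: 4 (Z)-2-{1-[4-(benzyloxy)phenyl]prop-1-en-2-yl}-4,4,5,5-tetramethyl-1,3,2-dioxaborolane
Conditions: B2pin2 (1.1 equiv), CuCl (5 mol%), P(p-tol)3 (6 mol%), NaOtBu (15 mol%), MeOH (2 equiv), THF, rt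
Reagents that add atoms: bis(pinacolato)diboron, CC1(C)OB(OC1(C)C)B1OC(C)(C)C(C)(C)O1
Why: Copper-catalysed formal hydroboration of an aryl alkyl alkyne, in which the boryl copper species adds syn with boron at the methyl-bearing carbon and copper at the benzylic carbon, and protonation by methanol with retention fixes the geometry with aryl and methyl cis.

Step 3
Reactants: 5 4-bromo-2-iodophenol
Product: 6 1-(benzyloxy)-4-bromo-2-iodobenzene
Conditions: BnBr (1.1 equiv), K2CO3, DMF, rt
Reagents that add atoms: benzyl bromide, BrCc1ccccc1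
Why: Williamson ether synthesis on an acidic phenol with a reactive benzylic halide, which does not disturb either aryl halide.

Step 4
Reactants: 4 (Z)-alkenyl pinacol boronate; 6 1-(benzyloxy)-4-bromo-2-iodobenzene
Product: 7 1-(benzyloxy)-2-{(E)-1-[4-(benzyloxy)phenyl]prop-1-en-2-yl}-4-bromobenzene
Conditions: Pd(dppf)Cl2 (3 mol%), K3PO4 (3 equiv), 1,4-dioxane/H2O 5:1, 60 °C
Reagents that add atoms: none
Why: Suzuki–Miyaura coupling in which zerovalent palladium inserts into the C–I bond well before the C–Br bond of the electron-rich ring at this temperature, while transmetalation and reductive elimination keep the alkene geometry, so the (E)-alkene with the two arenes trans should result.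

Step 5
Reactants: 7 (E)-alpha-methylstilbene bromide
Product: 8 1-(benzyloxy)-2-{(2R)-1-[4-(benzyloxy)phenyl]propan-2-yl}-4-bromobenzene
Conditions: [Ir(cod)(L1)][B(3,5-(CF3)2C6H3)4] (1–2 mol%; L1 = (S)-4-tert-butyl-2-[2-(di-o-tolylphosphino)phenyl]-4,5-dihydrooxazole), H2 (50 bar), CH2Cl2, rt
Reagents that add atoms: none
Why: Iridium N,P-ligand catalysed asymmetric hydrogenation of an unfunctionalised (E)-trisubstituted aryl alkene, in which syn addition of H2 to the alkene face left open by the ligand sets the (R) centre and neither the aryl bromide nor the benzyl ethers are hydrogenolysed by the cationic catalyst.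

Step 6
Reactants: 8 (R)-1,2-diarylpropane bromide; 9 methyl acrylate
Product: 10 methyl (E)-3-{4-(benzyloxy)-3-[(2R)-1-(4-(benzyloxy)phenyl)propan-2-yl]phenyl}prop-2-enoate
Conditions: Pd(OAc)2 (5 mol%), P(o-tol)3 (10 mol%), Et3N (2 equiv), DMF, 100 °C
Reagents that add atoms: none
Why: Mizoroki–Heck reaction of an aryl bromide with an acrylate gives the (E)-cinnamate through syn insertion and syn beta-hydride elimination, and the non-acidic benzylic stereocentre is not touched.

Step 7
Reactants: 10 methyl (E)-cinnamate
Product: 11 (E)-3-{4-(benzyloxy)-3-[(2R)-1-(4-(benzyloxy)phenyl)propan-2-yl]phenyl}prop-2-en-1-ol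
Conditions: i-Bu2AlH (2.5 equiv), CH2Cl2, −78 °C; aq potassium sodium tartrate
Reagents that add atoms: none
Why: 1,2-Reduction of a conjugated ester by DIBAL-H at low temperature gives the allylic alcohol without conjugate reduction or loss of alkene geometry.

Step 8
Reactants: 11 (E)-cinnamyl alcohol
Product: 12 tert-butyl (E)-3-{4-(benzyloxy)-3-[(2R)-1-(4-(benzyloxy)phenyl)propan-2-yl]phenyl}prop-2-en-1-yl carbonate
Conditions: Boc2O (1.3 equiv), n-Bu4NHSO4 (5 mol%), aq NaOH, CH2Cl2, 0 °C to rt
Reagents that add atoms: di-tert-butyl dicarbonate, CC(C)(C)OC(=O)OC(=O)OC(C)(C)C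
Why: Phase-transfer O-acylation of a primary allylic alcohol with Boc2O is the standard access to tert-butyl cinnamyl carbonates, whose tert-butoxide by-product is too hindered to compete as a nucleophile in step 11.

Step 9
Reactants: 13 4-(benzyloxy)benzaldehyde; 14 vinylmagnesium bromide
Product: 15 rac-1-[4-(benzyloxy)phenyl]prop-2-en-1-ol
Conditions: THF, −78 to 0 °C; aqueous work-up
Reagents that add atoms: none
Why: Grignard 1,2-addition to a non-enolisable aromatic aldehyde gives the racemic allylic alcohol, whose stereocentre is sorted out in step 10.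

Step 10
Reactants: 15 rac-1-[4-(benzyloxy)phenyl]prop-2-en-1-ol
Product: 16 (S)-1-[4-(benzyloxy)phenyl]prop-2-en-1-ol
Conditions: immobilised Candida antarctica lipase B (Novozym 435), vinyl acetate (3 equiv), MTBE, 30 °C, stopped slightly beyond half conversion; chromatography
Reagents that add atoms: none
Why: Lipase-catalysed kinetic resolution by irreversible transesterification, in which the enzyme should acylate the (R)-alcohol (aryl as large group, vinyl as medium group), so the unreacted (S)-alcohol is recovered enantioenriched under neutral conditions that avoid allylic transposition.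

Step 11
Reactants: 16 (S)-1-[4-(benzyloxy)phenyl]prop-2-en-1-ol; 12 (E)-cinnamyl tert-butyl carbonate
Product: 19 1-(benzyloxy)-4-[(1R)-1-{[(1S)-1-(4-(benzyloxy)phenyl)prop-2-en-1-yl]oxy}prop-2-en-1-yl]-2-[(2R)-1-(4-(benzyloxy)phenyl)propan-2-yl]benzene, via lithium alkoxide 17 (not isolated), via copper alkoxide 18 (not isolated)
Conditions: 16 (1.5 equiv), n-BuLi, THF, 0 °C; CuI, rt; then 12, [Ir(cod)Cl]2 (2 mol%), L2 (4 mol%; L2 = (Ra,R,R)-O,O'-(1,1'-binaphthalene-2,2'-diyl) N,N-bis(1-phenylethyl)phosphoramidite, pre-activated with n-PrNH2), THF, rt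
Reagents that add atoms: none
Why: Iridium-catalysed asymmetric allylic etherification (Tsuji–Trost-type substitution through a cyclometalated iridium phosphoramidite), in which the monovalent copper alkoxide attacks the aryl-bearing allyl terminus, the ligand dictates the new (R) C–O centre and the (S) centre of the alkoxide is carried through unchanged, as is established for copper alkoxides of chiral secondary allylic alcohols.

Step 12
Reactants: 19 pseudo-meso bis(1-arylallyl) ether
Product: 20 (2R,3R,4S,5S)-2-{4-(benzyloxy)-3-[(2R)-1-(4-(benzyloxy)phenyl)propan-2-yl]phenyl}-5-[4-(benzyloxy)phenyl]-3,4-dimethyloxolane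
Conditions: Fe(acac)3 (30 mol%), 2,4,6-triisopropylbenzenethiol (20 mol%), PhSiH3 (3 equiv, syringe pump), EtOH/THF 1:1, 0.005 M, 50 °C, argon
Reagents that add atoms: none
Why: Proposed new method: an iron hydride made from Fe(acac)3 and PhSiH3 transfers a hydrogen atom to the CH2 terminus of either vinyl group, the secondary 3-oxa-5-hexenyl radical formed at C3 (or C4) adds to the internal carbon of the other vinyl group, and the exocyclic primary radical takes hydrogen from the thiol, whose thiyl radical is returned to the cycle by iron and silane; the closest known reaction type is the metal-hydride hydrogen-atom-transfer reductive cyclisation of simple 1,6-dienes such as diallyl ethers and diallylamines to 3,4-dimethyl five-membered rings, which has not been run on a 1,1'-diaryl bis-allyl ether or asked to deliver this stereotetrad. The only ring formed, the tetrahydrofuran, closes by a 5-exo-trig radical addition that makes the C3–C4 bond. C3 (R) and C4 (S) are set by substrate control from C2 and C5 through a chair-like 5-hexenyl transition state in which both aryl groups of the (2R,5S) ether are pseudo-equatorial, the methyl on the radical carbon points away from the adjacent aryl group, and the 1,5-cis preference of 1-methyl-5-hexenyl radicals places the two new methyl groups cis. The step needs the 2,3-trans, 3,4-cis, 4,5-trans diastereomer, and the pseudo-meso arrangement secures it because initiation at either alkene passes through pseudo-mirror-related transition states to the same ring. It also needs ring closure to outrun simple reduction and alkene migration to the aryl enol ether, which the rate-enhancing oxygen in the chain, high dilution, slow silane addition and a catalytic amount of thiol should provide, while fragmentation of the beta-alkoxy radical to an alkene and an alkoxy radical is too slow to matter.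

Step 13
Reactants: 20 tri-O-benzyl tetrahydrofuran
Product: 21 4-[(2R,3R,4S,5S)-5-(4-hydroxyphenyl)-3,4-dimethyloxolan-2-yl]-2-[(2R)-1-(4-hydroxyphenyl)propan-2-yl]phenol
Conditions: H2 (1 atm), Pd/C (10 wt% palladium on carbon), EtOAc, rt, followed by LC-MS and filtered as soon as debenzylation is complete
Reagents that add atoms: none
Why: Catalytic hydrogenolysis cleaves the three aryl benzyl ethers much faster than the two dialkyl benzylic C–O bonds of the ring in a neutral aprotic solvent, so a reaction stopped at completion should leave the tetrahydrofuran and all five stereocentres intact.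

Compound list
1 | 1-(benzyloxy)-4-iodobenzene | Ic1ccc(OCc2ccccc2)cc1 | starting material
2 | propyne | CC#C | starting material
3 | 1-(benzyloxy)-4-(prop-1-yn-1-yl)benzene | CC#Cc1ccc(OCc2ccccc2)cc1 | intermediate
4 | (Z)-2-{1-[4-(benzyloxy)phenyl]prop-1-en-2-yl}-4,4,5,5-tetramethyl-1,3,2-dioxaborolane | C/C(B1OC(C)(C)C(C)(C)O1)=C\c1ccc(OCc2ccccc2)cc1 | intermediate
5 | 4-bromo-2-iodophenol | Oc1ccc(Br)cc1I | starting material
6 | 1-(benzyloxy)-4-bromo-2-iodobenzene | Brc1ccc(OCc2ccccc2)c(I)c1 | intermediate
7 | 1-(benzyloxy)-2-{(E)-1-[4-(benzyloxy)phenyl]prop-1-en-2-yl}-4-bromobenzene | Brc1ccc(OCc2ccccc2)c(/C(C)=C/c2ccc(OCc3ccccc3)cc2)c1 | intermediate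
8 | 1-(benzyloxy)-2-{(2R)-1-[4-(benzyloxy)phenyl]propan-2-yl}-4-bromobenzene | Brc1ccc(OCc2ccccc2)c([C@H](C)Cc2ccc(OCc3ccccc3)cc2)c1 | intermediate
9 | methyl acrylate | C=CC(=O)OC | starting material
10 | methyl (E)-3-{4-(benzyloxy)-3-[(2R)-1-(4-(benzyloxy)phenyl)propan-2-yl]phenyl}prop-2-enoate | COC(=O)/C=C/c1ccc(OCc2ccccc2)c([C@H](C)Cc2ccc(OCc3ccccc3)cc2)c1 | intermediate
11 | (E)-3-{4-(benzyloxy)-3-[(2R)-1-(4-(benzyloxy)phenyl)propan-2-yl]phenyl}prop-2-en-1-ol | OC/C=C/c1ccc(OCc2ccccc2)c([C@H](C)Cc2ccc(OCc3ccccc3)cc2)c1 | intermediate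
12 | tert-butyl (E)-3-{4-(benzyloxy)-3-[(2R)-1-(4-(benzyloxy)phenyl)propan-2-yl]phenyl}prop-2-en-1-yl carbonate | CC(C)(C)OC(=O)OC/C=C/c1ccc(OCc2ccccc2)c([C@H](C)Cc2ccc(OCc3ccccc3)cc2)c1 | intermediate
13 | 4-(benzyloxy)benzaldehyde | O=Cc1ccc(OCc2ccccc2)cc1 | starting material
14 | vinylmagnesium bromide | C=C[Mg]Br | starting material
15 | rac-1-[4-(benzyloxy)phenyl]prop-2-en-1-ol | C=CC(O)c1ccc(OCc2ccccc2)cc1 | intermediate
16 | (S)-1-[4-(benzyloxy)phenyl]prop-2-en-1-ol | C=C[C@@H](c1ccc(OCc2ccccc2)cc1)O | intermediate
17 | lithium (S)-1-[4-(benzyloxy)phenyl]prop-2-en-1-olate | C=C[C@@H](c1ccc(OCc2ccccc2)cc1)O[Li] | intermediate (not isolated)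
18 | monovalent copper (S)-1-[4-(benzyloxy)phenyl]prop-2-en-1-olate, CuOR | C=C[C@@H](c1ccc(OCc2ccccc2)cc1)O[Cu] | intermediate (not isolated)
19 | 1-(benzyloxy)-4-[(1R)-1-{[(1S)-1-(4-(benzyloxy)phenyl)prop-2-en-1-yl]oxy}prop-2-en-1-yl]-2-[(2R)-1-(4-(benzyloxy)phenyl)propan-2-yl]benzene | C=C[C@@H](c1ccc(OCc2ccccc2)cc1)O[C@H](C=C)c1ccc(OCc2ccccc2)c([C@H](C)Cc2ccc(OCc3ccccc3)cc2)c1 | intermediate
20 | (2R,3R,4S,5S)-2-{4-(benzyloxy)-3-[(2R)-1-(4-(benzyloxy)phenyl)propan-2-yl]phenyl}-5-[4-(benzyloxy)phenyl]-3,4-dimethyloxolane | C[C@@H]1[C@H](C)[C@@H](c2ccc(OCc3ccccc3)cc2)O[C@H]1c1ccc(OCc2ccccc2)c([C@H](C)Cc2ccc(OCc3ccccc3)cc2)c1 | intermediate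
21 | 4-[(2R,3R,4S,5S)-5-(4-hydroxyphenyl)-3,4-dimethyloxolan-2-yl]-2-[(2R)-1-(4-hydroxyphenyl)propan-2-yl]phenol | C[C@@H]1[C@H](C)[C@@H](c2ccc(O)cc2)O[C@H]1c1ccc(O)c([C@H](C)Cc2ccc(O)cc2)c1 | target

Total step count: 13 steps.

Longest linear sequence: 10 steps (steps 1, 2, 4, 5, 6, 7, 8, 11, 12, 13, from 1 and 2 to 21). Step 3 and steps 9–10 are side branches.

Steps most likely to fail

1. Step 12 (bears the label). Hydrogen delivery to the first radical may outrun ring closure and simply saturate a vinyl group. The metal may also take the hydrogen back and move the alkene into conjugation as an aryl enol ether. Hydrogen-atom transfer to the monosubstituted alkenes may be sluggish, and the closure may discriminate poorly between the ring faces. Fallback by known chemistry, setting out from diene 19: a thiyl-radical addition–cyclisation chain (PhSH, AIBN, dilute toluene, 80 °C), long used on diallyl ethers and diallylamines. The thiyl radical adds to the CH2 end of either vinyl group, the ring closes 5-exo at C3–C4 and the primary radical is capped by thiol hydrogen. This should give the two regioisomeric sulfides, (2R,3R,4S,5S)-4-methyl-3-[(phenylsulfanyl)methyl]oxolane F1 and (2R,3R,4S,5S)-3-methyl-4-[(phenylsulfanyl)methyl]oxolane F2, both carrying the aryl groups of 20. Nickel boride desulfurisation (NiCl2·6H2O, NaBH4, MeOH/THF, 0 °C) of the mixture turns each CH2SPh group into a methyl group, so both isomers converge, and the route is rejoined at 20.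

2. Step 11. The bulky secondary benzylic alkoxide may attack the unsubstituted allyl terminus, turnover may be slow, and the ligand may not override the resident stereocentre of the nucleophile, eroding diastereoselectivity. The fallback separates creation of the C2 centre from formation of the ether bond. Setting out from carbonate 12, iridium-catalysed allylic hydroxylation with hydrogencarbonate as hydroxide source ([Ir(cod)Cl]2, L2, KHCO3, aqueous THF) uses a small nucleophile and should give the branched (1R)-1-arylprop-2-en-1-ol F3. Acylation (ClCO2Me, pyridine, CH2Cl2, 0 °C) gives the branched (1R)-methyl carbonate F4. Rhodium-catalysed allylic etherification of F4 with copper alkoxide 18 (RhCl(PPh3)3 modified with P(OMe)3, THF, 0 °C to rt) is stereospecific with net retention and regioretentive, so it should deliver the (1R,1'S) ether, and the route is rejoined at 19.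

3. Step 5. The ortho-benzyloxy group twists ring A out of the alkene plane, so hydrogenation may be slow and the catalyst may distinguish the two alkene faces poorly. The fallback sets the same centre by hydroboration instead. Setting out from 6, iodide-selective Suzuki–Miyaura coupling with isopropenylboronic acid pinacol ester (Pd(dppf)Cl2, K3PO4, dioxane/H2O, 60 °C) gives 1-(benzyloxy)-4-bromo-2-(prop-1-en-2-yl)benzene F5. Catalytic asymmetric hydroboration of this 1,1-disubstituted aryl alkene with pinacolborane (chiral NHC–copper or chiral cobalt catalyst) gives the primary boronate 2-[(2R)-2-(2-(benzyloxy)-5-bromophenyl)propyl]-4,4,5,5-tetramethyl-1,3,2-dioxaborolane F6. B-alkyl Suzuki–Miyaura coupling of F6 with an excess of aryl iodide 1 (Pd(OAc)2, RuPhos, K2CO3, toluene/H2O), which reacts ahead of the aryl bromide, rejoins the route at 8 and makes steps 1, 2 and 4 unnecessary.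

Further compounds
F1 | step 12 | (2R,3R,4S,5S)-2-{4-(benzyloxy)-3-[(2R)-1-(4-(benzyloxy)phenyl)propan-2-yl]phenyl}-5-[4-(benzyloxy)phenyl]-4-methyl-3-[(phenylsulfanyl)methyl]oxolane | C(Sc1ccccc1)[C@@H]1[C@H](C)[C@@H](c2ccc(OCc3ccccc3)cc2)O[C@H]1c1ccc(OCc2ccccc2)c([C@H](C)Cc2ccc(OCc3ccccc3)cc2)c1
F2 | step 12 | (2R,3R,4S,5S)-2-{4-(benzyloxy)-3-[(2R)-1-(4-(benzyloxy)phenyl)propan-2-yl]phenyl}-5-[4-(benzyloxy)phenyl]-3-methyl-4-[(phenylsulfanyl)methyl]oxolane | C[C@@H]1[C@H](CSc2ccccc2)[C@@H](c2ccc(OCc3ccccc3)cc2)O[C@H]1c1ccc(OCc2ccccc2)c([C@H](C)Cc2ccc(OCc3ccccc3)cc2)c1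
F3 | step 11 | (1R)-1-{4-(benzyloxy)-3-[(2R)-1-(4-(benzyloxy)phenyl)propan-2-yl]phenyl}prop-2-en-1-ol | O[C@H](C=C)c1ccc(OCc2ccccc2)c([C@H](C)Cc2ccc(OCc3ccccc3)cc2)c1
F4 | step 11 | methyl (1R)-1-{4-(benzyloxy)-3-[(2R)-1-(4-(benzyloxy)phenyl)propan-2-yl]phenyl}prop-2-en-1-yl carbonate | COC(=O)O[C@H](C=C)c1ccc(OCc2ccccc2)c([C@H](C)Cc2ccc(OCc3ccccc3)cc2)c1
F5 | step 5 | 1-(benzyloxy)-4-bromo-2-(prop-1-en-2-yl)benzene | Brc1ccc(OCc2ccccc2)c(C(C)=C)c1
F6 | step 5 | 2-[(2R)-2-(2-(benzyloxy)-5-bromophenyl)propyl]-4,4,5,5-tetramethyl-1,3,2-dioxaborolane | Brc1ccc(OCc2ccccc2)c([C@H](C)CB2OC(C)(C)C(C)(C)O2)c1
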